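(The earlier runs and the new flask are simulated on assumed constants; noise was put on by code.)

**Ratio at rest.** The ratio ρ of back rate to forward rate in the coupling starts at zero, and the net rate is the forward rate times (one minus ρ). The suspects are a reversible coupling of starting material and coupling partner under free catalyst, release of free catalyst from precatalyst, and loss of free catalyst with starting material to spent catalyst. On that scheme free catalyst multiplies both directions, so it drops out of ρ.

the same everywhere: starting material 0.58 M

| run | coupling partner | precatalyst | remark | time |
|---|---|---|---|---|
| larch | 0.50 equiv | 0.1 mol% | run made earlier |  |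
| oak | 0.50 equiv | 0.15 mol% | run made earlier |  |
| flask | 0.500 equiv | 0.2 mol% |  | 15 d |

| run | time / d | starting material / % | product / % |
|---|---|---|---|
| larch | 0.833 | 96.5 | 3.8 |
| larch | 2.50 | 83.5 | 15.8 |
| larch | 4.00 | 79.8 | 20.6 |
| larch | 6.00 | 78.5 | 19.9 |
| larch | 10.0 | 79.8 | 19.4 |
| larch | 12.0 | 81.2 | 19.5 |
| oak | 2.08 | 83.5 | 18.0 |
| oak | 4.00 | 79.9 | 19.0 |
| oak | 6.00 | 79.8 | 18.9 |
| oak | 8.00 | 80.2 | 19.1 |
| oak | 10.0 | 80.4 | 20.8 |
| oak | 12.0 | 80.4 | 21.1 |

(scatter of a reading: 1 percentage point)

- the numbers in the tables scatter by 1 percentage point (one standard deviation)
- on the list of suspects stand: starting material + coupling partner + free catalyst <-> product + free catalyst; precatalyst -> free catalyst; starting material + free catalyst -> spent catalyst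
- the reaction counts as stopped when no species that holds the starting material changes by six tenths of a point or more over the second half of the time

- which holds at 15 d: what has brought the reaction to rest, or that it has not come to rest (the coupling partner has run out first / all of the starting material has reacted / forward and back rates have come level / it is still moving / no working catalyst is left)
- share of the starting material used up at 15 d
- product at 15 d, in percent of the starting material charged

**Start, slowing.** The larch run gains 3.8 % product by 0.833 d, a mean rate of 0.0456 d⁻¹ of the charge. Larch and oak both read level from 4.00 d. The means of those level readings show, with free catalyst held aside, that lost starting material multiplies the forward rate by 0.800 and lost coupling partner by 0.604. Per unit of free catalyst, the forward rate therefore ends near half its start. Meanwhile the back rate climbs from zero to meet it, and ρ reaches one at the level reading, a mean of 19.8 % product.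

**Rest constant.** Product over those two factors and the partner charged gives the rest constant K, the equilibrium constant, read as 1.41 L mol⁻¹, with the scatter of the readings.

**This flask.** The flask has the starting material and coupling partner of larch and twice its precatalyst, and it runs 15 d. Larch, with less precatalyst, reads level from 4.00 d. My reckoning puts the flask at ρ of one, with product 19.8 % and conversion 20.0 %.

The forecast reads: forward and back rates have come level, conversion 20 %, product 19.8 %, since “catalyst only sets how fast it is reached”. The flask's result reads: forward and back rates have come level, conversion 19.9 %, product 19.7 %.

    starting material + coupling partner + free catalyst ⇌ product + free catalyst, rate k1*[starting material]*[coupling partner]*[free catalyst] forward; the back reaction follows from the equilibrium constant (K = 1.40 L mol⁻¹, k = 1.60 L² mol⁻² min⁻¹)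
    precatalyst → free catalyst (k = 3.30 × 10⁻⁴ min⁻¹)
    starting material + free catalyst → spent catalyst (k = 1.80 × 10⁻⁴ L mol⁻¹ min⁻¹)

**Check.** At 15.0 d the forward coupling alone would halve starting material in 6.8 d, far shorter than the 11000 d of the path to spent catalyst. Free catalyst stands at 21.7 % of the catalyst charged at 15.0 d. On the read K, the flask's contents at 15.0 d put ρ at 0.990. A neighbour flask, alike but with 2.00 equiv coupling partner, holds 54.2 % product at 15.0 d, and its contents on the same K put ρ at 0.990.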